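**Retrosynthetic overview**
1. The enone C(=O)–Cα bond is cut: rhodium-catalysed hydroacylation of 4-ethynylphenol by 2,4-dihydroxy-3,5-diprenylbenzaldehyde gives the target directly, without protecting groups, and syn addition sets the (E) geometry.
2. Enabling feature: the free C2'–OH on the resorcinol ring, ortho to the carbon (C1') that carries the acyl group. This salicyl unit O–C2'–C1'–C(=O) chelates rhodium and allows activation of the formyl C–H bond.
3. The aldehyde comes from resorcinol bis-MOM ether by three successive MOM-directed ortho-metalations (C2 prenyl, C4 prenyl, C6 formyl), then MOM removal.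
4. No ring is formed in the route: both benzene rings are bought (resorcinol, 4-ethynylphenol).

Key step: step 6

Assumption: the target has no stereocentre; its only stereo-element is the (E) enone double bond, so "single enantiomer" is read as the single (E) isomer.

**Step 1**
Reactants: 1 resorcinol
Product: 2 1,3-bis(methoxymethoxy)benzene
Conditions: NaH, DMF, 0 °C; MOMCl, 0 °C → rt
Reagents that add atoms: chloromethyl methyl ether (MOMCl), COCCl
Why: Williamson-type O-alkylation of the bis-phenoxide should install two MOM ethers, which are strong ortho-lithiation directors and can later be removed with mild acid that prenyl groups tolerate.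

**Step 2**
Reactants: 2 1,3-bis(methoxymethoxy)benzene; 3 prenyl bromide (1-bromo-3-methylbut-2-ene)
Product: 5 1,3-bis(methoxymethoxy)-2-(3-methylbut-2-en-1-yl)benzene, via aryllithium 4 (not isolated)
Conditions: n-BuLi, THF, 0 °C; CuI (10 mol%), 3, −78 °C → rt
Reagents that add atoms: none
Why: Directed ortho-metalation should occur at C2, whose C–H is flanked by both OMOM groups, and copper-catalysed allylation of 4 should take place at the primary carbon of 3 (SN2) because SN2' attack would build a quaternary benzylic carbon.

**Step 3**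
Reactants: 5 1,3-bis(methoxymethoxy)-2-(3-methylbut-2-en-1-yl)benzene; 3 prenyl bromide
Product: 7 1,3-bis(methoxymethoxy)-2,4-bis(3-methylbut-2-en-1-yl)benzene, via aryllithium 6 (not isolated)
Conditions: s-BuLi, TMEDA, THF, −78 °C; CuI (10 mol%), 3, −78 °C → rt
Reagents that add atoms: none
Why: A second directed ortho-metalation under kinetic control should lithiate C4 (C4 and C6 are equivalent by symmetry) faster than the benzylic–allylic CH2 is deprotonated, and the copper-catalysed SN2 allylation then repeats step 2.

**Step 4**
Reactants: 7 1,3-bis(methoxymethoxy)-2,4-bis(3-methylbut-2-en-1-yl)benzene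
Product: 10 2,4-bis(methoxymethoxy)-3,5-bis(3-methylbut-2-en-1-yl)benzaldehyde, via aryllithium 8 (not isolated), via lithium hemiaminal alkoxide 9 (not isolated)
Conditions: s-BuLi, TMEDA, THF, −78 °C; DMF, −78 → 0 °C; H2O
Reagents that add atoms: N,N-dimethylformamide (DMF), CN(C)C=O
Why: The only ring position still ortho to an OMOM group is C6, so directed ortho-metalation and Bouveault-type formylation with DMF should give a single aldehyde, the tetrahedral adduct 9 surviving until the aqueous quench and so preventing over-addition.

**Step 5**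
Reactants: 10 2,4-bis(methoxymethoxy)-3,5-bis(3-methylbut-2-en-1-yl)benzaldehyde
Product: 11 2,4-dihydroxy-3,5-bis(3-methylbut-2-en-1-yl)benzaldehyde
Conditions: 3 M aq. HCl, MeOH, 40 °C
Reagents that add atoms: none
Why: Acid-catalysed acetal exchange with methanol should cleave both aryl MOM ethers under conditions mild enough to leave the ortho-prenyl phenols uncyclised, any transient dimethyl acetal of the aldehyde reverting in the aqueous acid.

**Step 6**
Reactants: 11 2,4-dihydroxy-3,5-bis(3-methylbut-2-en-1-yl)benzaldehyde; 12 4-ethynylphenol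
Product: 13 (E)-1-[2,4-dihydroxy-3,5-bis(3-methylbut-2-en-1-yl)phenyl]-3-(4-hydroxyphenyl)prop-2-en-1-one
Conditions: [RhCl(cod)]2 (2.5 mol%), dppf (5.5 mol%), Na2CO3 (10 mol%), toluene, 80 °C, slow addition of 12 (1.5 equiv)
Reagents that add atoms: none
Why: Base should generate a rhodium(I) phenoxide at O2 of 11, whose ortho formyl C–H adds oxidatively to give a five-membered O,C-chelated acyl–Rh(III) hydride (Rh–O2–C2–C1–C(acyl)); alkyne 12 then inserts syn into Rh–H with Rh at its unsubstituted carbon, and C(acyl)–C(vinyl) reductive elimination with retention releases the enone and returns Rh(I). The closest known reaction type is the rhodium/bisphosphine-catalysed intermolecular hydroacylation of alkynes with salicylaldehydes to 2-hydroxyaryl alkenyl ketones. No ring of the product is closed; the only ring involved is the transient five-membered acyl rhodacycle, whose chelation should suppress decarbonylation. No stereocentre is formed; the (E) geometry follows from syn hydrometalation, which places the acyl and aryl groups trans. The step needs linear regioselectivity, chemoselectivity for the alkyne over the two prenyl alkenes and tolerance of three free phenols: the monosubstituted aryl alkyne should steer Rh to its unhindered terminus under the wide-bite-angle ligand, the trisubstituted prenyl alkenes are poor ligands and sit meta to the formyl group so cannot insert intramolecularly, and only O2 can form the chelate that activates the C–H bond. Slow addition of 12 keeps its concentration low and should limit rhodium-mediated alkyne oligomerisation.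

**Compound list**
1 | resorcinol | Oc1cccc(O)c1 | starting material
2 | 1,3-bis(methoxymethoxy)benzene | COCOc1cccc(OCOC)c1 | intermediate
3 | prenyl bromide (1-bromo-3-methylbut-2-ene) | CC(C)=CCBr | starting material
4 | [2,6-bis(methoxymethoxy)phenyl]lithium | COCOc1cccc(OCOC)c1[Li] | intermediate
5 | 1,3-bis(methoxymethoxy)-2-(3-methylbut-2-en-1-yl)benzene | COCOc1cccc(OCOC)c1CC=C(C)C | intermediate
6 | [2,4-bis(methoxymethoxy)-3-(3-methylbut-2-en-1-yl)phenyl]lithium | COCOc1ccc([Li])c(OCOC)c1CC=C(C)C | intermediate
7 | 1,3-bis(methoxymethoxy)-2,4-bis(3-methylbut-2-en-1-yl)benzene | COCOc1ccc(CC=C(C)C)c(OCOC)c1CC=C(C)C | intermediate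
8 | [2,4-bis(methoxymethoxy)-3,5-bis(3-methylbut-2-en-1-yl)phenyl]lithium | COCOc1c([Li])cc(CC=C(C)C)c(OCOC)c1CC=C(C)C | intermediate
9 | lithium [2,4-bis(methoxymethoxy)-3,5-bis(3-methylbut-2-en-1-yl)phenyl](dimethylamino)methanolate | COCOc1c(C([O-])N(C)C)cc(CC=C(C)C)c(OCOC)c1CC=C(C)C.[Li+] | intermediate
10 | 2,4-bis(methoxymethoxy)-3,5-bis(3-methylbut-2-en-1-yl)benzaldehyde | COCOc1c(C=O)cc(CC=C(C)C)c(OCOC)c1CC=C(C)C | intermediate
11 | 2,4-dihydroxy-3,5-bis(3-methylbut-2-en-1-yl)benzaldehyde | O=Cc1cc(CC=C(C)C)c(O)c(CC=C(C)C)c1O | intermediate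
12 | 4-ethynylphenol | C#Cc1ccc(O)cc1 | starting material
13 | (E)-1-[2,4-dihydroxy-3,5-bis(3-methylbut-2-en-1-yl)phenyl]-3-(4-hydroxyphenyl)prop-2-en-1-one | CC(C)=CCc1cc(C(=O)/C=C/c2ccc(O)cc2)c(O)c(CC=C(C)C)c1O | target

**Step count and risks**
Total step count: 6. Longest linear sequence: 6 steps (1 → 2 → 5 → 7 → 10 → 11 → 13).

Steps most likely to fail:

1. Step 6 (key step). The hydrorhodation may give the wrong regiochemistry and so a branched enone. The terminal aryl alkyne may oligomerise on rhodium, a transient Rh–H may isomerise a prenyl group into conjugation, and the product may close to the flavanone by oxa-Michael addition. Fallback: form the same bond by acetylide addition and adjust the oxidation level afterwards. It sets out from 10 (step 5 is left out) and from 12, and comes back to the route at 13. Compound 12 is protected (MOMCl, i-Pr2NEt, CH2Cl2) as 1-ethynyl-4-(methoxymethoxy)benzene F1. Deprotonation (n-BuLi, THF, −78 °C) gives lithium [4-(methoxymethoxy)phenyl]acetylide F2, which should add to aldehyde 10 to give the racemic propargylic alcohol 1-[2,4-bis(methoxymethoxy)-3,5-bis(3-methylbut-2-en-1-yl)phenyl]-3-[4-(methoxymethoxy)phenyl]prop-2-yn-1-ol F3. Alkoxide-directed trans-hydroalumination (Red-Al, THF, 0 °C → rt) should give the racemic (E)-allylic alcohol (E)-1-[2,4-bis(methoxymethoxy)-3,5-bis(3-methylbut-2-en-1-yl)phenyl]-3-[4-(methoxymethoxy)phenyl]prop-2-en-1-ol F4. Oxidation with MnO2 (CH2Cl2, rt) removes the temporary carbinol centre and should give the tris-MOM chalcone (E)-1-[2,4-bis(methoxymethoxy)-3,5-bis(3-methylbut-2-en-1-yl)phenyl]-3-[4-(methoxymethoxy)phenyl]prop-2-en-1-one F5. Aqueous HCl in MeOH (40 °C) then removes the three MOM groups to give 13.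

2. Step 3. Deprotonation of the benzylic–allylic CH2 of the first prenyl group, which lies between two OMOM groups, may compete with ring lithiation, and SN2' attack on prenyl bromide may give a reverse-prenyl isomer. Fallback: introduce the C4 prenyl group by halogen–lithium exchange before any prenyl group is present, and keep the only directed metalation for the doubly activated site. It sets out from 2 (replacing steps 2 and 3) and comes back to the route at 7. Bromination of 2 (NBS, MeCN, 0 °C) should give 1-bromo-2,4-bis(methoxymethoxy)benzene F6. Bromine–lithium exchange (n-BuLi, THF, −78 °C) gives [2,4-bis(methoxymethoxy)phenyl]lithium F7, which with CuI (10 mol%) and 3 should give 2,4-bis(methoxymethoxy)-1-(3-methylbut-2-en-1-yl)benzene F8. Directed ortho-metalation between the two OMOM groups (n-BuLi, THF, 0 °C) gives [2,6-bis(methoxymethoxy)-3-(3-methylbut-2-en-1-yl)phenyl]lithium F9, and allylation with 3 (CuI cat.) gives 7.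

3. Step 4. With two prenyl groups present, lateral (benzylic–allylic) lithiation may again compete with lithiation at C6, leading to side-chain formylation or incomplete conversion. Fallback: replace the organolithium formylation by an electrophilic, phenol-directed one. It sets out from 7 and comes back to the route at 11, leaving out 10. MOM removal from 7 (3 M aq. HCl, MeOH, 40 °C) should give 2,4-bis(3-methylbut-2-en-1-yl)benzene-1,3-diol F10. Magnesium-mediated ortho-formylation (MgCl2, Et3N, paraformaldehyde, MeCN, reflux) can only attack C6, the single free position ortho to a phenol, and should give 11.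

**Further compounds**
F1 | step 6 | 1-ethynyl-4-(methoxymethoxy)benzene | C#Cc1ccc(OCOC)cc1
F2 | step 6 | lithium [4-(methoxymethoxy)phenyl]acetylide | [Li]C#Cc1ccc(OCOC)cc1
F3 | step 6 | rac-1-[2,4-bis(methoxymethoxy)-3,5-bis(3-methylbut-2-en-1-yl)phenyl]-3-[4-(methoxymethoxy)phenyl]prop-2-yn-1-ol | COCOc1ccc(C#CC(O)c2cc(CC=C(C)C)c(OCOC)c(CC=C(C)C)c2OCOC)cc1
F4 | step 6 | rac-(E)-1-[2,4-bis(methoxymethoxy)-3,5-bis(3-methylbut-2-en-1-yl)phenyl]-3-[4-(methoxymethoxy)phenyl]prop-2-en-1-ol | COCOc1ccc(/C=C/C(O)c2cc(CC=C(C)C)c(OCOC)c(CC=C(C)C)c2OCOC)cc1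
F5 | step 6 | (E)-1-[2,4-bis(methoxymethoxy)-3,5-bis(3-methylbut-2-en-1-yl)phenyl]-3-[4-(methoxymethoxy)phenyl]prop-2-en-1-one | COCOc1ccc(/C=C/C(=O)c2cc(CC=C(C)C)c(OCOC)c(CC=C(C)C)c2OCOC)cc1
F6 | step 3 | 1-bromo-2,4-bis(methoxymethoxy)benzene | COCOc1ccc(Br)c(OCOC)c1
F7 | step 3 | [2,4-bis(methoxymethoxy)phenyl]lithium | COCOc1ccc([Li])c(OCOC)c1
F8 | step 3 | 2,4-bis(methoxymethoxy)-1-(3-methylbut-2-en-1-yl)benzene | COCOc1ccc(CC=C(C)C)c(OCOC)c1
F9 | step 3 | [2,6-bis(methoxymethoxy)-3-(3-methylbut-2-en-1-yl)phenyl]lithium | COCOc1ccc(CC=C(C)C)c(OCOC)c1[Li]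
F10 | step 4 | 2,4-bis(3-methylbut-2-en-1-yl)benzene-1,3-diol | Oc1ccc(CC=C(C)C)c(O)c1CC=C(C)C
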